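Ring A of the target carries its oxygen at C3 (drimane numbering, used throughout), para to the methyl-bearing C10 and ortho to the methyl-bearing C4, so ring A is read as a dearomatised 2,4-dimethylphenol and C12=C8–C9 as the remnant of an allylsilane. The route rests on the C9–C10 disconnection: oxidation of phenol 20, whose C5 side chain carries an (R)-methoxy stereocentre at C6 and a Z-allylsilane, should close ring B, set C10 and C9 and release the 8(12)-methylene in one operation. The dienone 22 is then methylated at C4 with transposition into a C5=C6 enol ether, reduced at C1=C2 and carried through the 3,6-dione to the 6β-acetate and the umbelliferyl ether.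

Key step: step 13

Remark: allylic 1,3-strain with the C4 methyl group is assumed to hold H6 in the arene plane and the C6 methoxy group pseudo-axial on the face away from the allylsilane, so the (R)-ether is used and the dienone carries 6β-OMe; C6 is erased in step 14, so the opposite sense of induction would be corrected with the antipodal catalyst in step 6.

Step 1
Reactants: 1 2-bromo-1,3-dimethylbenzene
Product: 2 2-bromo-1,3-dimethyl-4-nitrobenzene
Conditions: HNO3 (1.05 equiv), H2SO4, AcOH, 0 °C to rt
Reagents that add atoms: nitric acid, O[N+](=O)[O-]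
Why: Electrophilic aromatic nitration; C4 is para to one methyl group and ortho to the other, whereas the position para to bromine is meta to both, so the 4-nitro isomer should dominate.

Step 2
Reactants: 2 2-bromo-1,3-dimethyl-4-nitrobenzene
Product: 3 3-bromo-2,4-dimethylaniline
Conditions: H2 (1 atm), sulfided Pt/C, EtOAc, rt
Reagents that add atoms: none
Why: Catalytic hydrogenation of the nitro group over sulfided platinum on carbon, a catalyst that should not hydrogenolyse the hindered aryl bromide.

Step 3
Reactants: 3 3-bromo-2,4-dimethylaniline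
Product: 5 3-bromo-2,4-dimethylphenol, via arenediazonium hydrogensulfate 4 (not isolated)
Conditions: NaNO2, 30% aq. H2SO4, 0 °C; then added to boiling 30% aq. H2SO4
Reagents that add atoms: water, O
Why: Diazotisation followed by thermal hydrolysis of the diazonium salt, the standard exchange of an aromatic amino group for hydroxyl.

Step 4
Reactants: 5 3-bromo-2,4-dimethylphenol
Product: 6 (3-bromo-2,4-dimethylphenoxy)triisopropylsilane
Conditions: i-Pr3SiCl, imidazole, DMF, rt
Reagents that add atoms: chlorotriisopropylsilane, CC(C)[Si](Cl)(C(C)C)C(C)C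
Why: Silylation of the phenol; the bulky triisopropylsilyl ether should withstand the organolithium, sodium hydride, aluminium hydride and Grignard steps that follow.

Step 5
Reactants: 6 (3-bromo-2,4-dimethylphenoxy)triisopropylsilane
Product: 8 2,6-dimethyl-3-(triisopropylsilyloxy)benzaldehyde, via aryllithium 7 (not isolated)
Conditions: n-BuLi, THF, −78 °C; DMF, −78 °C to rt; H2O
Reagents that add atoms: N,N-dimethylformamide, CN(C)C=O
Why: Bromine–lithium exchange and formylation of the aryllithium with DMF (Bouveault-type aldehyde synthesis); lithium sits meta to the silyloxy group, so no silyl migration is expected.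

Step 6
Reactants: 8 2,6-dimethyl-3-(triisopropylsilyloxy)benzaldehyde; 9 allenylboronic acid pinacol ester
Product: 11 (1R)-1-[2,6-dimethyl-3-(triisopropylsilyloxy)phenyl]but-3-yn-1-ol, via homopropargyl pinacol borate 10 (not isolated)
Conditions: (R)-TRIP phosphoric acid (10 mol%), 4 Å MS, toluene, 0 °C to rt; aqueous work-up
Reagents that add atoms: none
Why: Chiral phosphoric acid-catalysed propargylboration of the aldehyde through a closed six-membered SE2' transition state; by analogy with the allylboration model the (R)-acid should direct attack to the Re face and give the (R)-carbinol, to be confirmed by Mosher analysis.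

Step 7
Reactants: 11 (1R)-1-[2,6-dimethyl-3-(triisopropylsilyloxy)phenyl]but-3-yn-1-ol
Product: 12 {3-[(1R)-1-methoxybut-3-yn-1-yl]-2,4-dimethylphenoxy}triisopropylsilane
Conditions: NaH, MeI, THF, 0 °C to rt
Reagents that add atoms: iodomethane, CI
Why: Williamson etherification of the sodium alkoxide, which leaves the stereocentre and the aryl silyl ether untouched.

Step 8
Reactants: 12 {3-[(1R)-1-methoxybut-3-yn-1-yl]-2,4-dimethylphenoxy}triisopropylsilane
Product: 14 (5R)-5-[2,6-dimethyl-3-(triisopropylsilyloxy)phenyl]-5-methoxypent-2-yn-1-ol, via lithium acetylide 13 (not isolated)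
Conditions: n-BuLi, THF, −78 °C; (CH2O)n, −78 °C to rt; H2O
Reagents that add atoms: formaldehyde (as paraformaldehyde), C=O
Why: Deprotonation of the terminal alkyne and addition of the acetylide to formaldehyde supplies C11 and the propargylic hydroxyl that directs the next step.

Step 9
Reactants: 14 (5R)-5-[2,6-dimethyl-3-(triisopropylsilyloxy)phenyl]-5-methoxypent-2-yn-1-ol
Product: 16 (2Z,5R)-5-[2,6-dimethyl-3-(triisopropylsilyloxy)phenyl]-3-iodo-5-methoxypent-2-en-1-ol, via cyclic alkenylalanate 15 (not isolated)
Conditions: NaAlH2(OCH2CH2OMe)2 (Red-Al), THF, 0 °C to rt; EtOAc; then I2, THF, −78 to 0 °C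
Reagents that add atoms: iodine, II
Why: Hydroxyl-directed trans-hydroalumination places aluminium on C8 in a five-membered alkoxyalanate, and iodinolysis with retention gives the (Z)-3-iodoallylic alcohol, which fixes C7 trans to C11.

Step 10
Reactants: 16 (2Z,5R)-5-[2,6-dimethyl-3-(triisopropylsilyloxy)phenyl]-3-iodo-5-methoxypent-2-en-1-ol
Product: 17 tert-butyldiphenylsilyl ether of 16
Conditions: t-BuPh2SiCl, imidazole, CH2Cl2, rt
Reagents that add atoms: tert-butylchlorodiphenylsilane, CC(C)(C)[Si](Cl)(c1ccccc1)c1ccccc1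
Why: Silylation of the primary allylic alcohol; the bulky, weakly basic silyl ether should last until step 20 and resist ionisation next to the allylsilane.

Step 11
Reactants: 17 tert-butyldiphenylsilyl ether of 16; 18 (trimethylsilyl)methylmagnesium chloride
Product: 19 {3-[(1R,3Z)-5-(tert-butyldiphenylsilyloxy)-1-methoxy-3-(trimethylsilylmethyl)pent-3-en-1-yl]-2,4-dimethylphenoxy}triisopropylsilane
Conditions: Pd(PPh3)4 (5 mol%), THF, rt to 45 °C
Reagents that add atoms: none
Why: Kumada–Corriu cross-coupling of the alkenyl iodide with the silylmethyl Grignard reagent proceeds with retention of alkene geometry and gives the Z-allylsilane.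

Step 12
Reactants: 19 {3-[(1R,3Z)-5-(tert-butyldiphenylsilyloxy)-1-methoxy-3-(trimethylsilylmethyl)pent-3-en-1-yl]-2,4-dimethylphenoxy}triisopropylsilane
Product: 20 3-[(1R,3Z)-5-(tert-butyldiphenylsilyloxy)-1-methoxy-3-(trimethylsilylmethyl)pent-3-en-1-yl]-2,4-dimethylphenol
Conditions: Bu4NF (1.05 equiv), THF, 0 °C, 15 min; H2O
Reagents that add atoms: none
Why: Fluoride cleaves the aryl silyl ether much faster than the alkyl silyl ether because phenoxide is the better leaving group, and the short cold exposure should spare the allylsilane.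

Step 13
Reactants: 20 3-[(1R,3Z)-5-(tert-butyldiphenylsilyloxy)-1-methoxy-3-(trimethylsilylmethyl)pent-3-en-1-yl]-2,4-dimethylphenol
Product: 22 (6R,9S,10R)-11-(tert-butyldiphenylsilyloxy)-6β-methoxy-14-nordrima-1,4,8(12)-trien-3-one, via aryloxy(phenyl)iodanyl acetate 21 (not isolated)
Conditions: PhI(OAc)2 (1.1 equiv), (CF3)2CHOH/CH2Cl2 4:1, 0.01 M, −20 to 0 °C; then NaHCO3
Reagents that add atoms: none
Why: Proposed new method: ligand exchange at trivalent iodine gives aryloxyiodane 21, whose collapse with loss of iodobenzene in the ionising, non-nucleophilic fluoroalcohol leaves a phenoxenium-type cation with positive charge at C10 (para) and at C4 and C2 (ortho); the γ-carbon C9 of the tethered allylsilane attacks C10 anti to its C–Si bond and the β-silyl cation gives up silicon to acetate, which unveils the C8=C12 methylene, the closest known reaction type being the PhI(OAc)2-mediated intermolecular para-allylation of 4-alkylphenols with allyltrimethylsilane in fluorinated alcohols. Ring B closes in a 6-endo sense at the allylsilane (C8 and C9 both end up in the ring) through a chair, the geometry of a tetralin-forming cationic arene alkylation. C10: the arene face is chosen by the C6 stereocentre, because allylic 1,3-strain with the C4 methyl keeps H6 in the ring plane and the methoxy group pseudo-axial, so that C7 to C9 approach the opposite (α) face and the C10 methyl ends up β. C9: in the chair the Z-alkene places C11 equatorial, cis to the C10 methyl, with H9 axial. The step needs attack at C10 and not at C4, which the larger positive charge at the para carbon and the formation of the cross-conjugated 2,5-dienone should secure; both carbons carry methyl groups, so neither adduct can rearomatise. High dilution and low temperature are meant to suppress intermolecular trapping, quinone methide formation and protodesilylation.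

Step 14
Reactants: 22 (6R,9S,10R)-11-(tert-butyldiphenylsilyloxy)-6β-methoxy-14-nordrima-1,4,8(12)-trien-3-one
Product: 23 (9S,10R)-11-(tert-butyldiphenylsilyloxy)-6-methoxydrima-1,5,8(12)-trien-3-one
Conditions: KOtBu (1.5 equiv), MeI (3 equiv), t-BuOH/THF, 0 °C to rt
Reagents that add atoms: iodomethane, CI
Why: γ-Deprotonation at C6, the only enolisable position of the cross-conjugated dienone, gives an extended enolate that is methylated at its α-carbon C4 (deconjugative α-alkylation, as in the 4,4-dimethylation of steroidal enones), which creates the gem-dimethyl group, moves the alkene to C5=C6 as a methyl enol ether and erases the C6 stereocentre.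

Step 15
Reactants: 23 (9S,10R)-11-(tert-butyldiphenylsilyloxy)-6-methoxydrima-1,5,8(12)-trien-3-one
Product: 24 (9S,10R)-11-(tert-butyldiphenylsilyloxy)-6-methoxydrima-5,8(12)-dien-3-one
Conditions: [(Ph3P)CuH]6 (0.5 equiv), H2O (5 equiv), toluene/THF, rt
Reagents that add atoms: none
Why: Conjugate reduction with phosphine-stabilised copper hydride (Stryker reduction) is selective for the enone C1=C2 and should leave the enol ether, the 1,1-disubstituted alkene and the silyl ether untouched.

Step 16
Reactants: 24 (9S,10R)-11-(tert-butyldiphenylsilyloxy)-6-methoxydrima-5,8(12)-dien-3-one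
Product: 25 (5R,9S,10R)-11-(tert-butyldiphenylsilyloxy)drim-8(12)-ene-3,6-dione
Conditions: 1 M aq. HCl, THF, 0 °C
Reagents that add atoms: water, O
Why: Acid hydrolysis of the strained enol ether, in which C5 is protonated on the α-face away from the axial C10 and 4β methyl groups to give the trans-fused 5α-H dione; the cold dilute acid is chosen so that the 8(12)-alkene does not move into conjugation with the new C6 ketone.

Step 17
Reactants: 25 (5R,9S,10R)-11-(tert-butyldiphenylsilyloxy)drim-8(12)-ene-3,6-dione
Product: 26 (3S,5R,6R,9S,10R)-11-(tert-butyldiphenylsilyloxy)drim-8(12)-ene-3β,6β-diol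
Conditions: LiAlH4, THF, −20 to 0 °C; Fieser work-up
Reagents that add atoms: none
Why: Hydride reduction of both ketones: at C3 axial attack on the α-face gives the equatorial 3β-alcohol, and at C6 the β-face is closed by the syn-axial C10 and 4β methyl groups, so α-attack gives the axial 6β-alcohol.

Step 18
Reactants: 26 (3S,5R,6R,9S,10R)-11-(tert-butyldiphenylsilyloxy)drim-8(12)-ene-3β,6β-diol
Product: 27 (3S,5R,6R,9S,10R)-11-(tert-butyldiphenylsilyloxy)-3β-(triethylsilyloxy)drim-8(12)-en-6β-ol
Conditions: Et3SiCl (1.1 equiv), imidazole, CH2Cl2, 0 °C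
Reagents that add atoms: chlorotriethylsilane, CC[Si](Cl)(CC)CC
Why: Chemoselective silylation, since the equatorial 3β-hydroxyl reacts while the axial 6β-hydroxyl, flanked by two syn-axial methyl groups, should not.

Step 19
Reactants: 27 (3S,5R,6R,9S,10R)-11-(tert-butyldiphenylsilyloxy)-3β-(triethylsilyloxy)drim-8(12)-en-6β-ol
Product: 28 (3S,5R,6R,9S,10R)-11-(tert-butyldiphenylsilyloxy)-3β-(triethylsilyloxy)drim-8(12)-en-6β-yl acetate
Conditions: Ac2O, DMAP, pyridine, 60 °C
Reagents that add atoms: acetic anhydride, CC(=O)OC(C)=O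
Why: DMAP-catalysed acylation (Steglich-type nucleophilic catalysis) under forcing conditions should acetylate the hindered axial 6β-hydroxyl, the only free hydroxyl left.

Step 20
Reactants: 28 (3S,5R,6R,9S,10R)-11-(tert-butyldiphenylsilyloxy)-3β-(triethylsilyloxy)drim-8(12)-en-6β-yl acetate
Product: 29 (3S,5R,6R,9S,10R)-3β,11-dihydroxydrim-8(12)-en-6β-yl acetate
Conditions: Bu4NF (3 equiv), AcOH (3 equiv), THF, rt
Reagents that add atoms: none
Why: Fluoride-mediated cleavage of both silyl ethers, buffered with acetic acid so that the hindered acetate is not touched.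

Step 21
Reactants: 29 (3S,5R,6R,9S,10R)-3β,11-dihydroxydrim-8(12)-en-6β-yl acetate; 30 umbelliferone
Product: 31 7-{[(3S,5R,6R,9S,10R)-6β-acetoxy-3β-hydroxydrim-8(12)-en-11-yl]oxy}-2H-chromen-2-one (CNP0280740.4)
Conditions: PPh3, DIAD, THF, 0 °C to rt
Reagents that add atoms: none
Why: Mitsunobu etherification, in which the acidic phenol displaces the activated primary C11 oxygen by SN2 attack while the neopentylic secondary 3β-hydroxyl is too hindered to react; no stereocentre is involved.

Compound list
1 | 2-bromo-1,3-dimethylbenzene | Cc1cccc(C)c1Br | starting material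
2 | 2-bromo-1,3-dimethyl-4-nitrobenzene | Cc1ccc([N+](=O)[O-])c(C)c1Br | intermediate
3 | 3-bromo-2,4-dimethylaniline | Cc1ccc(N)c(C)c1Br | intermediate
4 | 3-bromo-2,4-dimethylbenzenediazonium hydrogensulfate (not isolated) | Cc1ccc([N+]#N)c(C)c1Br.OS(=O)(=O)[O-] | intermediate
5 | 3-bromo-2,4-dimethylphenol | Cc1ccc(O)c(C)c1Br | intermediate
6 | (3-bromo-2,4-dimethylphenoxy)triisopropylsilane | Cc1ccc(O[Si](C(C)C)(C(C)C)C(C)C)c(C)c1Br | intermediate
7 | [2,6-dimethyl-3-(triisopropylsilyloxy)phenyl]lithium (not isolated) | Cc1ccc(O[Si](C(C)C)(C(C)C)C(C)C)c(C)c1[Li] | intermediate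
8 | 2,6-dimethyl-3-(triisopropylsilyloxy)benzaldehyde | Cc1ccc(O[Si](C(C)C)(C(C)C)C(C)C)c(C)c1C=O | intermediate
9 | allenylboronic acid pinacol ester (4,4,5,5-tetramethyl-2-(propa-1,2-dien-1-yl)-1,3,2-dioxaborolane) | C=C=CB1OC(C)(C)C(C)(C)O1 | starting material
10 | pinacol borate of the (R)-homopropargylic alcohol 11 (not isolated) | Cc1ccc(O[Si](C(C)C)(C(C)C)C(C)C)c(C)c1[C@H](OB1OC(C)(C)C(C)(C)O1)CC#C | intermediate
11 | (1R)-1-[2,6-dimethyl-3-(triisopropylsilyloxy)phenyl]but-3-yn-1-ol | Cc1ccc(O[Si](C(C)C)(C(C)C)C(C)C)c(C)c1[C@H](O)CC#C | intermediate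
12 | {3-[(1R)-1-methoxybut-3-yn-1-yl]-2,4-dimethylphenoxy}triisopropylsilane | Cc1ccc(O[Si](C(C)C)(C(C)C)C(C)C)c(C)c1[C@H](OC)CC#C | intermediate
13 | lithium acetylide of 12 (not isolated) | Cc1ccc(O[Si](C(C)C)(C(C)C)C(C)C)c(C)c1[C@H](OC)CC#C[Li] | intermediate
14 | (5R)-5-[2,6-dimethyl-3-(triisopropylsilyloxy)phenyl]-5-methoxypent-2-yn-1-ol | Cc1ccc(O[Si](C(C)C)(C(C)C)C(C)C)c(C)c1[C@H](OC)CC#CCO | intermediate
15 | sodium cyclic alkenylalanate, aluminium bound to C8 and to the C11 oxygen (not isolated) | COCCO[Al-]1(OCCOC)OCC=C1C[C@@H](OC)c1c(C)ccc(O[Si](C(C)C)(C(C)C)C(C)C)c1C.[Na+] | intermediate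
16 | (2Z,5R)-5-[2,6-dimethyl-3-(triisopropylsilyloxy)phenyl]-3-iodo-5-methoxypent-2-en-1-ol | Cc1ccc(O[Si](C(C)C)(C(C)C)C(C)C)c(C)c1[C@H](OC)C/C(I)=C/CO | intermediate
17 | tert-butyl{[(2Z,5R)-5-[2,6-dimethyl-3-(triisopropylsilyloxy)phenyl]-3-iodo-5-methoxypent-2-en-1-yl]oxy}diphenylsilane | Cc1ccc(O[Si](C(C)C)(C(C)C)C(C)C)c(C)c1[C@H](OC)C/C(I)=C/CO[Si](c1ccccc1)(c1ccccc1)C(C)(C)C | intermediate
18 | (trimethylsilyl)methylmagnesium chloride | C[Si](C)(C)C[Mg]Cl | starting material
19 | {3-[(1R,3Z)-5-(tert-butyldiphenylsilyloxy)-1-methoxy-3-(trimethylsilylmethyl)pent-3-en-1-yl]-2,4-dimethylphenoxy}triisopropylsilane | Cc1ccc(O[Si](C(C)C)(C(C)C)C(C)C)c(C)c1[C@H](OC)C/C(C[Si](C)(C)C)=C/CO[Si](c1ccccc1)(c1ccccc1)C(C)(C)C | intermediate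
20 | 3-[(1R,3Z)-5-(tert-butyldiphenylsilyloxy)-1-methoxy-3-(trimethylsilylmethyl)pent-3-en-1-yl]-2,4-dimethylphenol (key-step precursor) | Cc1ccc(O)c(C)c1[C@H](OC)C/C(C[Si](C)(C)C)=C/CO[Si](c1ccccc1)(c1ccccc1)C(C)(C)C | intermediate
21 | acetoxy(phenyl)iodanyl ether of phenol 20 (not isolated) | CC(=O)OI(c1ccccc1)Oc1ccc(C)c([C@H](OC)C/C(C[Si](C)(C)C)=C/CO[Si](c2ccccc2)(c2ccccc2)C(C)(C)C)c1C | intermediate
22 | (6R,9S,10R)-11-(tert-butyldiphenylsilyloxy)-6β-methoxy-14-nordrima-1,4,8(12)-trien-3-one (4,10β-dimethyl dienone, 9β-CH2OSi) | C=C1C[C@@H](OC)C2=C(C)C(=O)C=C[C@]2(C)[C@H]1CO[Si](c1ccccc1)(c1ccccc1)C(C)(C)C | intermediate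
23 | (9S,10R)-11-(tert-butyldiphenylsilyloxy)-6-methoxydrima-1,5,8(12)-trien-3-one | C=C1CC(OC)=C2C(C)(C)C(=O)C=C[C@]2(C)[C@H]1CO[Si](c1ccccc1)(c1ccccc1)C(C)(C)C | intermediate
24 | (9S,10R)-11-(tert-butyldiphenylsilyloxy)-6-methoxydrima-5,8(12)-dien-3-one | C=C1CC(OC)=C2C(C)(C)C(=O)CC[C@]2(C)[C@H]1CO[Si](c1ccccc1)(c1ccccc1)C(C)(C)C | intermediate
25 | (5R,9S,10R)-11-(tert-butyldiphenylsilyloxy)drim-8(12)-ene-3,6-dione (5α-H, trans-fused) | C=C1CC(=O)[C@H]2C(C)(C)C(=O)CC[C@]2(C)[C@H]1CO[Si](c1ccccc1)(c1ccccc1)C(C)(C)C | intermediate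
26 | (3S,5R,6R,9S,10R)-11-(tert-butyldiphenylsilyloxy)drim-8(12)-ene-3β,6β-diol | C=C1C[C@@H](O)[C@H]2C(C)(C)[C@@H](O)CC[C@]2(C)[C@H]1CO[Si](c1ccccc1)(c1ccccc1)C(C)(C)C | intermediate
27 | (3S,5R,6R,9S,10R)-11-(tert-butyldiphenylsilyloxy)-3β-(triethylsilyloxy)drim-8(12)-en-6β-ol | C=C1C[C@@H](O)[C@H]2C(C)(C)[C@@H](O[Si](CC)(CC)CC)CC[C@]2(C)[C@H]1CO[Si](c1ccccc1)(c1ccccc1)C(C)(C)C | intermediate
28 | (3S,5R,6R,9S,10R)-11-(tert-butyldiphenylsilyloxy)-3β-(triethylsilyloxy)drim-8(12)-en-6β-yl acetate | C=C1C[C@@H](OC(C)=O)[C@H]2C(C)(C)[C@@H](O[Si](CC)(CC)CC)CC[C@]2(C)[C@H]1CO[Si](c1ccccc1)(c1ccccc1)C(C)(C)C | intermediate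
29 | (3S,5R,6R,9S,10R)-3β,11-dihydroxydrim-8(12)-en-6β-yl acetate | C=C1C[C@@H](OC(C)=O)[C@H]2C(C)(C)[C@@H](O)CC[C@]2(C)[C@H]1CO | intermediate
30 | umbelliferone (7-hydroxy-2H-chromen-2-one) | Oc1ccc2ccc(=O)oc2c1 | starting material
31 | 7-{[(3S,5R,6R,9S,10R)-6β-acetoxy-3β-hydroxydrim-8(12)-en-11-yl]oxy}-2H-chromen-2-one (CNP0280740.4) | C=C1C[C@@H](OC(C)=O)[C@H]2C(C)(C)[C@@H](O)CC[C@]2(C)[C@H]1COc1ccc2ccc(=O)oc2c1 | target

Total step count: 21. Longest linear sequence: 21 steps (1 to 31); 9, 18 and 30 are purchased.

Steps most likely to fail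

Step 13 (Proposed new method). The cyclisation can fail in several ways:
- attack at the ortho carbon C4 instead of C10;
- loss of a methyl proton to a quinone methide;
- protodesilylation or oxidation of the allylsilane in the acidic oxidising medium before ring closure;
- incomplete face selection. The two diastereomers become enantiomers once C6 is erased in step 14, so they must be separated at 22.

Fallback: oxidation and C–C bond formation are separated. It sets out from 20. PhI(OAc)2 in methanol at 0 °C, the standard para-methoxylation of 4-alkylphenols, should give the para-quinol methyl ether F1 (both C10 epimers), which is isolated. A catalytic amount of Me3SiOTf in CH2Cl2 at −78 °C should then ionise the tertiary, doubly allylic ether, and the allylsilane closes ring B (Hosomi–Sakurai substitution of an ionisable ether), which comes back to the route at 22. Both operations are established reaction types, but the ring closure is the same C9–C10 event as in step 13, so this fallback answers only failures caused by the oxidant or the medium. A polarity-reversed closure (phenoxide onto an allylic electrophile) is not offered, because an allyl cation or allyl–metal complex would react at C12 as readily as at C9.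

Step 21. SN2 displacement at the β-branched C11 may be slow, so that elimination towards the 9(11),8(12)-diene or decomposition of the betaine takes over. Fallback: the roles are reversed so that no substitution at C11 is needed. From 29, palladium-catalysed C–O coupling of the primary alcohol with commercial 7-bromocoumarin ([(allyl)PdCl]2, RockPhos, Cs2CO3, toluene, 90 °C; Buchwald-type etherification of a primary alcohol with an aryl bromide) should lead directly to 31. The hindered 3β-hydroxyl should not compete, and no new compound is made on the way (F0).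

Step 6. The di-ortho-substituted, twisted aldehyde may react slowly or with poor enantioselectivity under catalyst control, and every later stereocentre depends on this one. Fallback: the stereocentre is set by a stoichiometric chiral reagent and the alkyne is built afterwards. From 8, Brown allylation with B-allyldiisopinocampheylborane made from (+)-B-methoxydiisopinocampheylborane and allylmagnesium bromide (Et2O, −78 °C; NaOH/H2O2 work-up) should give the (R)-homoallylic alcohol F2. NaH/MeI gives its methyl ether F3. Lemieux–Johnson cleavage (OsO4 cat., NaIO4, 2,6-lutidine, dioxane/H2O) gives the β-methoxy aldehyde F4. Seyferth–Gilbert homologation with the Ohira–Bestmann reagent (dimethyl (1-diazo-2-oxopropyl)phosphonate, K2CO3, MeOH) returns to the route at 12.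

Further compounds
F1 | step 13 | 4-methoxy-2,4-dimethyl-3-[(1R,3Z)-5-(tert-butyldiphenylsilyloxy)-1-methoxy-3-(trimethylsilylmethyl)pent-3-en-1-yl]cyclohexa-2,5-dien-1-one (para-quinol methyl ether, both C10 epimers) | COC1(C)C=CC(=O)C(C)=C1[C@H](OC)C/C(C[Si](C)(C)C)=C/CO[Si](c1ccccc1)(c1ccccc1)C(C)(C)C
F0 | step 21 | none | none
F2 | step 6 | (1R)-1-[2,6-dimethyl-3-(triisopropylsilyloxy)phenyl]but-3-en-1-ol | Cc1ccc(O[Si](C(C)C)(C(C)C)C(C)C)c(C)c1[C@H](O)CC=C
F3 | step 6 | {3-[(1R)-1-methoxybut-3-en-1-yl]-2,4-dimethylphenoxy}triisopropylsilane | Cc1ccc(O[Si](C(C)C)(C(C)C)C(C)C)c(C)c1[C@H](OC)CC=C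
F4 | step 6 | (3R)-3-[2,6-dimethyl-3-(triisopropylsilyloxy)phenyl]-3-methoxypropanal | Cc1ccc(O[Si](C(C)C)(C(C)C)C(C)C)c(C)c1[C@H](OC)CC=O
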